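**Assumption:** the target is taken as the open 6α-hydroxy-18-aldehyde drawn in the SMILES; it is the ring-chain tautomer of the 6α,18-lactol released in the last step.

**Numbering used in names:** labdane numbering for decalin and chain (C18 = 4α carbon, C19 = 4β methyl, C20 = 10β methyl, C17 = 8β methyl, chain C11–C15, C16 = 13-methyl); furanone atoms are primed.

## Retrosynthetic overview

1. Target ⇐ acid unmasking of a 6α,18-lactol methyl ether; the butenolide (formed last) ⇐ syn methylcupration/lactonisation of a γ-hydroxy ynoate whose carbinol centre (C5′) comes from a catalytic asymmetric alkynylation.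
2. (13E)-alkene ⇐ zirconium-catalysed methylalumination of a C13 alkyne plus ethylene oxide; the alkyne ⇐ δ-lactone (lactol, Ohira–Bestmann).
3. 6α-oxygen ⇐ 1,5-hydrogen transfer to the C18 alkoxyl radical, then ether → lactone → masked lactol.
4. Decalin ⇐ one cation–olefin cascade of an acyclic epoxy-alcohol dienoate: ring A, then ring B, then the δ-lactone close in a single operation; the C3 oxygen is erased afterwards.
5. Acyclic precursor ⇐ (2E,6E)-farnesyl bromide + tert-butyl acetate, SeO2 ω-oxidation, Sharpless epoxidation (source of all decalin stereochemistry).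

## Route

**Step 1**
Reactants: 1 (2E,6E)-farnesyl bromide; 2 tert-butyl acetate
Product: 4 tert-butyl (4E,8E)-5,9,13-trimethyltetradeca-4,8,12-trienoate, via lithium enolate of tert-butyl acetate 3 (not isolated)
Conditions: LiN(i-Pr)2, THF, −78 °C; then 1, DMPU, −78 → 0 °C
Reagents that add atoms: none
Why: SN2 alkylation of a lithium ester enolate by a primary allylic bromide, which leaves both E alkenes untouched.

**Step 2**
Reactants: 4 tert-butyl (4E,8E)-5,9,13-trimethyltetradeca-4,8,12-trienoate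
Product: 5 tert-butyl (4E,8E,12E)-14-hydroxy-5,9,13-trimethyltetradeca-4,8,12-trienoate
Conditions: SeO2 (cat.), t-BuOOH, salicylic acid (cat.), CH2Cl2, rt
Reagents that add atoms: tert-butyl hydroperoxide, CC(C)(C)OO
Why: SeO2 allylic oxidation (ene/[2,3] sequence, Sharpless–Umbreit conditions) selects the E methyl of the terminal isopropylidene, giving the E-CH2OH that later becomes the equatorial C18.

**Step 3**
Reactants: 5 tert-butyl (4E,8E,12E)-14-hydroxy-5,9,13-trimethyltetradeca-4,8,12-trienoate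
Product: 6 tert-butyl (4E,8E)-11-[(2S,3S)-3-(hydroxymethyl)-3-methyloxiran-2-yl]-5,9-dimethylundeca-4,8-dienoate
Conditions: Ti(OiPr)4 (cat.), L-(+)-diethyl tartrate (cat.), t-BuOOH, 4 Å MS, CH2Cl2, −20 °C
Reagents that add atoms: tert-butyl hydroperoxide, CC(C)(C)OO
Why: Sharpless asymmetric epoxidation touches only the allylic-alcohol alkene and, with the L-tartrate, gives the (2S,3S)-epoxide that fixes the absolute configuration of the whole decalin.

**Step 4 (key step)**
Reactants: 6 tert-butyl (4E,8E)-11-[(2S,3S)-3-(hydroxymethyl)-3-methyloxiran-2-yl]-5,9-dimethylundeca-4,8-dienoate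
Product: 7 3β,18-dihydroxy-14,15,16-trinorlabdan-13,8α-olide
Conditions: MeAlCl2 (3.5 equiv), CH2Cl2, −78 → −40 °C; aq. KNaC4H4O6
Reagents that add atoms: none
Why: Proposed new method: the free hydroxymethyl becomes an Al alkoxide that chelates the epoxide oxygen (holding the C18–H bonds away from the anti-periplanar alignment needed for a competing hydride shift), so the epoxide opens at tertiary C4 with inversion while C5=C10 and C8=C9 add through a chair–chair, all-anti array and the tert-butyl ester carbonyl traps the C8 cation on the α face with loss of isobutene, closing ring A, ring B and the δ-lactone in that order and setting 3β-OH, 4α-CH2OH (the E substituent ends equatorial), 5α-H, 10β-Me, 9α-H and 8α-O at once; closest known reaction types are the MeAlCl2-promoted epoxide-initiated cation–olefin polycyclisation of oxidosqualene-type epoxides and acid- or ester-terminated cyclisations that give sclareolide-type lactones.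

**Step 5**
Reactants: 7 3β,18-dihydroxy-14,15,16-trinorlabdan-13,8α-olide
Product: 8 3β,18-O-thiocarbonyl-14,15,16-trinorlabdan-13,8α-olide (six-membered cyclic thionocarbonate)
Conditions: 1,1'-thiocarbonyldiimidazole, DMAP (cat.), toluene, 80 °C
Reagents that add atoms: 1,1'-thiocarbonyldiimidazole, S=C(n1ccnc1)n1ccnc1
Why: thiocarbonylation of the 1,3-diol (equatorial 3β-OH and equatorial 4α-CH2OH) closes a trans-fused cyclic thionocarbonate without touching a stereocentre.

**Step 6**
Reactants: 8 3β,18-O-thiocarbonyl-14,15,16-trinorlabdan-13,8α-olide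
Product: 10 18-hydroxy-14,15,16-trinorlabdan-13,8α-olide, via S-tributylstannyl thiocarbonate 9 (not isolated)
Conditions: Bu3SnH, AIBN (cat.), toluene, 110 °C; then aq. KF, rt
Reagents that add atoms: none
Why: Barton-type radical deoxygenation of a cyclic thionocarbonate fragments toward the secondary C3 radical (not the primary C18 one), which is reduced to CH2, and fluoride work-up frees the primary 18-OH.

**Step 7**
Reactants: 10 18-hydroxy-14,15,16-trinorlabdan-13,8α-olide
Product: 11 6α,18-epoxy-14,15,16-trinorlabdan-13,8α-olide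
Conditions: PhI(OAc)2, I2, cyclohexane, hν (visible), rt
Reagents that add atoms: none
Why: Suárez hypoiodite reaction: the C18 alkoxyl radical abstracts the peri 6α-hydrogen through a six-membered transition state (1,5-hydrogen transfer) and the oxidative ring closure from the equatorial 4α-CH2O can only occur on the α face, so C6 becomes 6α-O.

**Step 8**
Reactants: 11 6α,18-epoxy-14,15,16-trinorlabdan-13,8α-olide
Product: 12 14,15,16-trinorlabdane-13,8α:18,6α-diolide
Conditions: RuCl3 (cat.), NaIO4, CCl4/MeCN/H2O, rt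
Reagents that add atoms: sodium periodate, [Na+].[O-]I(=O)(=O)=O
Why: RuO4 oxidation of a cyclic ether to a lactone occurs at the accessible C18 methylene, since the remaining 6β C–H is shielded by the two axial methyls (C19, C20).

**Step 9**
Reactants: 12 14,15,16-trinorlabdane-13,8α:18,6α-diolide
Product: 15 18-methoxy-6α,18-epoxy-14,15,16-trinorlabdan-13,8α-olide (C18 epimers), via lithium enolate of the δ-lactone 13 (not isolated), via γ-lactol 14 (not isolated)
Conditions: LiN(i-Pr)2, THF, −78 °C; then i-Bu2AlH, −78 °C; aq. KNaC4H4O6; then MeOH, PPTS, rt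
Reagents that add atoms: methanol, CO
Why: the enolisable δ-lactone is masked in situ as its lithium enolate while the non-enolisable γ-lactone (quaternary C4) is reduced to the lactol, which is fixed by acid-catalysed acetalisation; the anomeric C18 centre is erased in the last step.

**Step 10**
Reactants: 15 18-methoxy-6α,18-epoxy-14,15,16-trinorlabdan-13,8α-olide
Product: 17 18-methoxy-6α,18-epoxy-15,16-dinorlabd-13-yn-8α-ol, via δ-lactol 16 (not isolated)
Conditions: i-Bu2AlH, CH2Cl2, −78 °C; then MeOH, K2CO3, dimethyl (1-diazo-2-oxopropyl)phosphonate, −78 °C → rt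
Reagents that add atoms: dimethyl (1-diazo-2-oxopropyl)phosphonate, CC(=O)C(=[N+]=[N-])P(=O)(OC)OC
Why: partial reduction to the lactol, whose open hydroxy-aldehyde form undergoes Ohira–Bestmann (Seyferth–Gilbert) homologation to the terminal alkyne and releases the 8α tertiary alcohol; the acetal is stable to base.

**Step 11**
Reactants: 17 18-methoxy-6α,18-epoxy-15,16-dinorlabd-13-yn-8α-ol; 18 ethylene oxide
Product: 21 (13E)-15-(hydroxymethyl)-18-methoxy-6α,18-epoxylabd-13-en-8α-ol, via alkenyl(dimethyl)alane 19 (not isolated), via lithium alkenylaluminate 20 (not isolated)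
Conditions: Me3Al, Cp2ZrCl2 (20 mol %), H2O (1 equiv), CH2Cl2, −20 °C; then n-BuLi, THF, −78 °C; then 18, −78 → 0 °C
Reagents that add atoms: trimethylaluminium, C[Al](C)C
Why: Negishi zirconium-catalysed carboalumination is a syn addition (methyl to C13, Al to C14) that fixes the E trisubstituted alkene, and the derived alanate opens ethylene oxide with retention of alkene geometry.

**Step 12**
Reactants: 21 (13E)-15-(hydroxymethyl)-18-methoxy-6α,18-epoxylabd-13-en-8α-ol
Product: 22 (13E)-8α-hydroxy-18-methoxy-6α,18-epoxylabd-13-ene-15-carbaldehyde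
Conditions: Dess–Martin periodinane, NaHCO3, CH2Cl2, 0 °C
Reagents that add atoms: none
Why: buffered Dess–Martin oxidation converts the primary alcohol only (the tertiary 8-OH is inert) and keeps the β,γ-unsaturated aldehyde out of conjugation.

**Step 13**
Reactants: 22 (13E)-8α-hydroxy-18-methoxy-6α,18-epoxylabd-13-ene-15-carbaldehyde; 23 methyl propiolate
Product: 25 methyl (4R)-4-hydroxy-4-[(13E)-8α-hydroxy-18-methoxy-6α,18-epoxylabd-13-en-15-yl]but-2-ynoate, via ethylzinc acetylide 24 (not isolated)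
Conditions: (S)-BINOL (40 mol %), Et2Zn, HMPA, CH2Cl2, rt; then Ti(OiPr)4; then 22, rt
Reagents that add atoms: none
Why: catalytic asymmetric alkynylzinc addition to an aldehyde; the (S)-BINOL–titanium complex is expected to deliver the alkynyl group to the Si face, giving the R carbinol (future C5′) under reagent control, as the decalin centres are too remote to interfere.

**Step 14**
Reactants: 25 methyl (4R)-4-hydroxy-4-[(13E)-8α-hydroxy-18-methoxy-6α,18-epoxylabd-13-en-15-yl]but-2-ynoate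
Product: 27 (5R)-5-[(13E)-8α-hydroxy-18-methoxy-6α,18-epoxylabd-13-en-15-yl]-4-methylfuran-2(5H)-one, via (Z)-hydroxy enoate 26 (not isolated)
Conditions: MeLi, CuI, THF, −78 °C; then 25, −78 °C; aq. NH4Cl, rt
Reagents that add atoms: lithium dimethylcuprate, [Li+].C[Cu-]C
Why: syn carbocupration of the ynoate places the carbinol carbon cis to the ester, so the (Z)-γ-hydroxy enoate lactonises on work-up to the 4-methylbutenolide without touching C5′.

**Step 15**
Reactants: 27 (5R)-5-[(13E)-8α-hydroxy-18-methoxy-6α,18-epoxylabd-13-en-15-yl]-4-methylfuran-2(5H)-one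
Product: 28 (5R)-5-[(13E)-6α,8α-dihydroxy-18-oxolabd-13-en-15-yl]-4-methylfuran-2(5H)-one (CNP0143336.1)
Conditions: aq. HCl (0.5 M), THF, rt
Reagents that add atoms: water, O
Why: mild acetal hydrolysis frees the lactol/6α-hydroxy aldehyde; the acid leaves the base-sensitive C5′ centre, the tertiary alcohol and the alkene unchanged.

## Compound list

1 | (2E,6E)-farnesyl bromide | BrC/C=C(\C)CC/C=C(\C)CCC=C(C)C | starting material
2 | tert-butyl acetate | CC(=O)OC(C)(C)C | starting material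
3 | lithium enolate of tert-butyl acetate | [Li+].[O-]C(=C)OC(C)(C)C | intermediate
4 | tert-butyl (4E,8E)-5,9,13-trimethyltetradeca-4,8,12-trienoate | CC(C)(C)OC(=O)CC/C=C(\C)CC/C=C(\C)CCC=C(C)C | intermediate
5 | tert-butyl (4E,8E,12E)-14-hydroxy-5,9,13-trimethyltetradeca-4,8,12-trienoate | CC(C)(C)OC(=O)CC/C=C(\C)CC/C=C(\C)CC/C=C(\C)CO | intermediate
6 | tert-butyl (4E,8E)-11-[(2S,3S)-3-(hydroxymethyl)-3-methyloxiran-2-yl]-5,9-dimethylundeca-4,8-dienoate | CC(C)(C)OC(=O)CC/C=C(\C)CC/C=C(\C)CC[C@@H]1O[C@@]1(C)CO | intermediate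
7 | 3β,18-dihydroxy-14,15,16-trinorlabdan-13,8α-olide | O=C1CC[C@@H]2[C@@]3(C)CC[C@H](O)[C@@](C)(CO)[C@@H]3CC[C@@]2(C)O1 | intermediate
8 | 3β,18-O-thiocarbonyl-14,15,16-trinorlabdan-13,8α-olide | O=C1CC[C@@H]2[C@@]3(C)CC[C@@H]4OC(=S)OC[C@@]4(C)[C@@H]3CC[C@@]2(C)O1 | intermediate
9 | 18-O-[(tributylstannylsulfanyl)carbonyl]-14,15,16-trinorlabdan-13,8α-olide | O=C1CC[C@@H]2[C@@]3(C)CCC[C@@](C)(COC(=O)S[Sn](CCCC)(CCCC)CCCC)[C@@H]3CC[C@@]2(C)O1 | intermediate
10 | 18-hydroxy-14,15,16-trinorlabdan-13,8α-olide | O=C1CC[C@@H]2[C@@]3(C)CCC[C@@](C)(CO)[C@@H]3CC[C@@]2(C)O1 | intermediate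
11 | 6α,18-epoxy-14,15,16-trinorlabdan-13,8α-olide | O=C1CC[C@@H]2[C@@]3(C)CCC[C@@]4(C)CO[C@H]([C@H]34)C[C@@]2(C)O1 | intermediate
12 | 14,15,16-trinorlabdane-13,8α:18,6α-diolide | O=C1CC[C@@H]2[C@@]3(C)CCC[C@@]4(C)C(=O)O[C@H]([C@H]34)C[C@@]2(C)O1 | intermediate
13 | lithium C12=C13 enolate of 12 | [Li+].[O-]C1=CC[C@@H]2[C@@]3(C)CCC[C@@]4(C)C(=O)O[C@H]([C@H]34)C[C@@]2(C)O1 | intermediate
14 | 18-hydroxy-6α,18-epoxy-14,15,16-trinorlabdan-13,8α-olide (γ-lactol) | O=C1CC[C@@H]2[C@@]3(C)CCC[C@@]4(C)C(O)O[C@H]([C@H]34)C[C@@]2(C)O1 | intermediate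
15 | 18-methoxy-6α,18-epoxy-14,15,16-trinorlabdan-13,8α-olide | O=C1CC[C@@H]2[C@@]3(C)CCC[C@@]4(C)C(OC)O[C@H]([C@H]34)C[C@@]2(C)O1 | intermediate
16 | 18-methoxy-6α,18:8α,13-diepoxy-14,15,16-trinorlabdan-13-ol (δ-lactol) | OC1CC[C@@H]2[C@@]3(C)CCC[C@@]4(C)C(OC)O[C@H]([C@H]34)C[C@@]2(C)O1 | intermediate
17 | 18-methoxy-6α,18-epoxy-15,16-dinorlabd-13-yn-8α-ol | C#CCC[C@@H]1[C@@]2(C)CCC[C@@]3(C)C(OC)O[C@H]([C@H]23)C[C@@]1(C)O | intermediate
18 | ethylene oxide | C1CO1 | starting material
19 | [(13E)-8α-(dimethylaluminiooxy)-18-methoxy-6α,18-epoxy-15-norlabd-13-en-14-yl]dimethylalane | C[Al](C)/C=C(\C)CC[C@@H]1[C@@]2(C)CCC[C@@]3(C)C(OC)O[C@H]([C@H]23)C[C@@]1(C)O[Al](C)C | intermediate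
20 | lithium butyl(dimethyl)[(13E)-15-norlabd-13-en-14-yl]aluminate of 19 | [Li+].CCCC[Al-](C)(C)/C=C(\C)CC[C@@H]1[C@@]2(C)CCC[C@@]3(C)C(OC)O[C@H]([C@H]23)C[C@@]1(C)O[Al](C)C | intermediate
21 | (13E)-15-(hydroxymethyl)-18-methoxy-6α,18-epoxylabd-13-en-8α-ol | OCC/C=C(\C)CC[C@@H]1[C@@]2(C)CCC[C@@]3(C)C(OC)O[C@H]([C@H]23)C[C@@]1(C)O | intermediate
22 | (13E)-8α-hydroxy-18-methoxy-6α,18-epoxylabd-13-ene-15-carbaldehyde | O=CC/C=C(\C)CC[C@@H]1[C@@]2(C)CCC[C@@]3(C)C(OC)O[C@H]([C@H]23)C[C@@]1(C)O | intermediate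
23 | methyl propiolate | C#CC(=O)OC | starting material
24 | methyl 3-(ethylzincio)prop-2-ynoate | CC[Zn]C#CC(=O)OC | intermediate
25 | methyl (4R)-4-hydroxy-4-[(13E)-8α-hydroxy-18-methoxy-6α,18-epoxylabd-13-en-15-yl]but-2-ynoate | COC(=O)C#C[C@H](O)C/C=C(\C)CC[C@@H]1[C@@]2(C)CCC[C@@]3(C)C(OC)O[C@H]([C@H]23)C[C@@]1(C)O | intermediate
26 | methyl (2Z,4R)-4-hydroxy-3-methyl-4-[(13E)-8α-hydroxy-18-methoxy-6α,18-epoxylabd-13-en-15-yl]but-2-enoate | COC(=O)/C=C(/C)[C@H](O)C/C=C(\C)CC[C@@H]1[C@@]2(C)CCC[C@@]3(C)C(OC)O[C@H]([C@H]23)C[C@@]1(C)O | intermediate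
27 | (5R)-5-[(13E)-8α-hydroxy-18-methoxy-6α,18-epoxylabd-13-en-15-yl]-4-methylfuran-2(5H)-one | CC1=CC(=O)O[C@@H]1C/C=C(\C)CC[C@@H]1[C@@]2(C)CCC[C@@]3(C)C(OC)O[C@H]([C@H]23)C[C@@]1(C)O | intermediate
28 | (5R)-5-[(13E)-6α,8α-dihydroxy-18-oxolabd-13-en-15-yl]-4-methylfuran-2(5H)-one (CNP0143336.1) | CC1=CC(=O)O[C@@H]1C/C=C(\C)CC[C@@H]1[C@@]2(C)CCC[C@@](C)(C=O)[C@@H]2[C@@H](O)C[C@@]1(C)O | target

## Step count and risks

Total steps: 15. Longest linear sequence: 15 (1 → 28).

**Step 4 (cascade cyclisation on the free epoxy alcohol).** The risks are a hydride shift from C18 or C3 to the C4 cation (aldehyde or ketone instead of cyclisation) and interrupted mono-cyclisation. The fallback sets out from 6 and uses the silyl-protected substrate, a different promoter and a stepwise deoxygenation. The primary alcohol is silylated (t-BuMe2SiCl, imidazole) to tert-butyl (4E,8E)-11-[(2S,3S)-3-{[tert-butyl(dimethyl)silyl]oxymethyl}-3-methyloxiran-2-yl]-5,9-dimethylundeca-4,8-dienoate F1. Cyclisation with SnCl4 in CH2Cl2 at −78 °C gives 3β-hydroxy-18-[tert-butyl(dimethyl)silyloxy]-14,15,16-trinorlabdan-13,8α-olide F2. The 3β-hydroxyl is converted with 1,1'-thiocarbonyldiimidazole to the 3β-O-(imidazol-1-ylcarbonothioyl) ester F3, which Bu3SnH/AIBN reduces to 18-[tert-butyl(dimethyl)silyloxy]-14,15,16-trinorlabdan-13,8α-olide F4. HF·pyridine removes silicon, and the route is rejoined at 10.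

**Step 7 (remote C–H etherification).** The neopentyl C18 alkoxyl radical may lose formaldehyde (β-scission) faster than it abstracts the 6α-hydrogen. The fallback sets out from 10 and replaces the alkoxyl radical by a carboxylate-directed metal-oxo hydroxylation. Oxidation with TEMPO (cat.), NaOCl (cat.) and NaClO2 in buffered MeCN gives 14,15,16-trinorlabdan-13,8α-olid-18-oic acid F5. Treatment with [Fe(PDP)(MeCN)2](SbF6)2 and H2O2 in MeCN hydroxylates the γ C6–H next to the equatorial carboxylate and lactonises, so the route is rejoined at 12 without passing through 11.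

**Step 13 (asymmetric alkynylation).** The β,γ-unsaturated aldehyde may isomerise, and the enantioselectivity at a centre remote from all others is hard to secure and to assay. The fallback sets out from 17 and takes C5′ from a chiral epoxide, closing the butenolide by metathesis. After methylalumination as in step 11, the alanate opens (S)-2-(prop-1-en-2-yl)oxirane at its CH2 terminus to give (13E)-15-[(1R)-1-hydroxy-2-methylprop-2-en-1-yl]-18-methoxy-6α,18-epoxylabd-13-en-8α-ol F6. Acryloyl chloride/Et3N acylates only the secondary alcohol to give the corresponding (1R)-acrylate F7. Ring-closing metathesis with second-generation Grubbs catalyst (toluene, 80 °C) forms the 4-methylbutenolide, and the route is rejoined at 27.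

## Further compounds

F1 | step 4 | tert-butyl (4E,8E)-11-[(2S,3S)-3-{[tert-butyl(dimethyl)silyl]oxymethyl}-3-methyloxiran-2-yl]-5,9-dimethylundeca-4,8-dienoate | CC(C)(C)OC(=O)CC/C=C(\C)CC/C=C(\C)CC[C@@H]1O[C@@]1(C)CO[Si](C)(C)C(C)(C)C
F2 | step 4 | 3β-hydroxy-18-[tert-butyl(dimethyl)silyloxy]-14,15,16-trinorlabdan-13,8α-olide | O=C1CC[C@@H]2[C@@]3(C)CC[C@H](O)[C@@](C)(CO[Si](C)(C)C(C)(C)C)[C@@H]3CC[C@@]2(C)O1
F3 | step 4 | 3β-O-(imidazol-1-ylcarbonothioyl)-18-[tert-butyl(dimethyl)silyloxy]-14,15,16-trinorlabdan-13,8α-olide | O=C1CC[C@@H]2[C@@]3(C)CC[C@H](OC(=S)n4ccnc4)[C@@](C)(CO[Si](C)(C)C(C)(C)C)[C@@H]3CC[C@@]2(C)O1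
F4 | step 4 | 18-[tert-butyl(dimethyl)silyloxy]-14,15,16-trinorlabdan-13,8α-olide | O=C1CC[C@@H]2[C@@]3(C)CCC[C@@](C)(CO[Si](C)(C)C(C)(C)C)[C@@H]3CC[C@@]2(C)O1
F5 | step 7 | 14,15,16-trinorlabdan-13,8α-olid-18-oic acid | O=C1CC[C@@H]2[C@@]3(C)CCC[C@@](C)(C(=O)O)[C@@H]3CC[C@@]2(C)O1
F6 | step 13 | (13E)-15-[(1R)-1-hydroxy-2-methylprop-2-en-1-yl]-18-methoxy-6α,18-epoxylabd-13-en-8α-ol | C=C(C)[C@H](O)C/C=C(\C)CC[C@@H]1[C@@]2(C)CCC[C@@]3(C)C(OC)O[C@H]([C@H]23)C[C@@]1(C)O
F7 | step 13 | (1R)-1-[(13E)-8α-hydroxy-18-methoxy-6α,18-epoxylabd-13-en-15-yl]-2-methylprop-2-en-1-yl acrylate | C=C(C)[C@H](OC(=O)C=C)C/C=C(\C)CC[C@@H]1[C@@]2(C)CCC[C@@]3(C)C(OC)O[C@H]([C@H]23)C[C@@]1(C)O
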